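Remark on numbering: all arene intermediates are numbered as the target indane (C2 carries the two methyl groups, C4 the future acetoxymethyl arm, C5 the future 2-chloroethyl arm, C6 the future butanoyloxymethyl arm, C7 the aromatic hydrogen). Intermediates 10 and 11 are racemic diastereomer mixtures whose stereocentres vanish on aromatisation.

## Analysis of the target

The target is an achiral indane: a benzene ring fused to a 2,2-dimethylcyclopentane, with an acetoxymethyl, a 2-chloroethyl and a butanoyloxymethyl arm on the contiguous positions C4, C5 and C6, and C7 as the only aromatic C–H. There is no stereocentre, so the problem is purely one of regiochemistry on a pentasubstituted benzene. The two benzylic esters differ only in their acyl groups, which forbids any late step that frees both oxygens together or lets acyl groups exchange. Both esters sit on electron-rich benzylic carbons that ionise easily under acid. The primary chloride can eliminate to a styrene under strong base, and it lies within reach of a nucleophilic oxygen on the C4 or C6 methylene (six-membered ether closure). The difficulty is therefore to place five different carbon substituents in a fixed order around one ring and to keep the C4 and C6 oxygen arms distinct to the end. Two features are used. The cyclopentane half C1–C2(Me)2–C3 is mirror-symmetric about the plane through C2 and the midpoint of C3a–C7a, so a C3a–C7a unit taken from a 4,4-dimethylcyclopentene can be joined to a C4–C5–C6–C7 unit in either sense with the same result. The oxygen on the C4 methylene and the end carbon of the C5 arm can be tied into one six-membered cyclic ether (C4–CH2–O–CH2–CH2–C5), which hides both arms and sets them apart from the C6 arm.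

## Retrosynthetic reasoning

17 to 16. The last bond made is the C–O bond between the C4 benzylic carbon and acetate. Cutting here, rather than at the butanoate or at a C–Cl bond, leaves dichloride 16, in which the benzylic chloride is the only site a carboxylate displaces at a useful rate. The acetate, the most easily ionised group of the target, then meets no further step.

16 to 15 to 14. Both C–Cl bonds of 16 are traced to one oxygen atom: the C4 benzylic carbon and the terminal carbon of the C5 arm are joined through oxygen in the cyclic ether of 14. Forward, a halide-delivering Lewis acid has to cut only the benzylic C–O bond (giving 15), and the freed primary alcohol is then exchanged for chloride. The gain is that the C4 and C5 arms travel as one inert ring, and C4 and C6 are never at the same functional stage.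

14 to 13 to 12. The butanoate of 14 comes from alcohol 13 and this from methyl ester 12, so that the C6 carbinol carbon is at the carboxyl level when the ring is built. Reduction and acylation are placed before the ether opening on purpose. With the ester still present, the freed 2-hydroxyethyl arm on C5 would sit ortho to a methyl ester and should close to a δ-lactone; the butanoyloxymethyl group of 14 offers it no six-membered acyl transfer.

12 to 6 and 9 (key disconnection). The benzene ring of 12 is cut at C7–C7a and C3a–C4. This gives the two-carbon unit C3a–C7a with the whole cyclopentane (enamine 9) and the four-carbon unit C4–C5–C6–C7 with all three arms (pyranone 6), whose lactone bridge leaves as CO2. This cut is chosen because it alone uses the symmetry of the cyclopentane: either end of the enamine double bond may bond to either end of the pyranone diene. In 6 the pyranone C3–H becomes C7–H, the ester-bearing C4 becomes C6, and the fusion carbons C4a and C8a become C5 and C4. The dihydropyran oxygen must therefore be attached through CH2 to C8a (the [3,4-b] fusion, oxygen at position 7); the isomer with oxygen on the C4a side would deliver the two arms interchanged. Forward, an electron-rich alkene must add across C3 and C6 of an electron-poor 2-pyranone, CO2 must leave, and the amine must be eliminated.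

9 to 7 and 8. Enamine 9 is cut at the C–N bond to ketone 7 and amine 8. The only demand is that the double bond lie on the side away from the quaternary carbon.

6 to 5 to 3 and 4, and 3 to 1 and 2. The pyranone is opened at the lactone O–C(=O) bond to keto diester 5, and 5 at its C=C bond to the 2,4-dioxo ester 3 and ylide 4. Compound 3 is cut between C4 of ketone 1 and an oxalyl carbon of 2. This order fixes the regiochemistry in the first step (acylation of the C4 enolate of 1) and takes from 4 the two pyranone carbons that later become C7 or leave as CO2. A shorter conjugate-addition route to 5 is kept only as a reserve, because four-membered ring formation and ring enlargement are expected to interfere there.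

## Alternatives that were turned down

Alternative 1: The cyclopentane is disconnected at C3–C3a and traced to a cyclobutane spiro-fused at C7a of a non-aromatic six-membered ring. In the forward key step, catalytic sulfonic acid would ionise the tertiary, doubly allylic alcohol A2 (hydroxyl and vinyl on the future C5). A cyclobutane CH2 would shift from the spiro carbon to the neighbouring cationic carbon, enlarging the four-membered ring to the cyclopentane, and proton loss would give the arene A1.
- For: relief of four-ring strain and aromatisation drive the shift, the symmetric spiro ring makes every possible migration give the same product, and the step has no regiochemical question. On that point it is stronger than the chosen route, which depends on the double-bond position in 9.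
- Against: the two silyloxymethyl arms of A1 on C4 and C6 are chemically almost the same, so telling acetate from butanoate would rest on a modest steric difference in a mono-desilylation. The cation of the key step is flanked by two allylic silyl ethers that can ionise or eliminate under the same acid. A2 itself (a strained spiro ring on a cross-conjugated six-membered ring already carrying both oxygenated arms) has no short assembly. The vinyl group needs hydroboration and chlorination, so about six steps follow the key step.
- In comparison: the chosen route gives up the built-in certainty of the rearrangement but gets the three arms differentiated by construction in 12 (ester carbon against cyclic ether) from two fragments of one or two steps each.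

Alternative 2: The benzene ring is disconnected into a conjugated diyne (C3a, C4, C5, C6) and a tethered terminal alkyne (C7a, C7), and the C4 and C5 substituents into a malonate unit. Heating triyne A4 with a malonate nucleophile under basic conditions would form C3a–C7a and C6–C7, closing both rings to an indane-fused aryne. The aryne would then insert into a malonate C–C bond to give A3, with the ester on C4 and the acetate arm on C5.
- For: two rings and four carbon–carbon bonds arise in one operation from a linear precursor. The three arms of A3 arrive chemically distinct (silyl ether, aryl ester, aliphatic ester), which matches the chosen route on differentiation and beats it on bonds formed per step.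
- Against: the site of enolate attack on the unsymmetrical aryne is only a balance between ring-fusion distortion (favouring C5) and the inductive pull of the silyloxymethyl group on C6 (favouring C4), with no structural guarantee. The unactivated all-carbon tether needs a high temperature at which base can isomerise the propargylic positions. The endgame must reduce a doubly ortho-substituted benzoate after converting the aliphatic ester, again about six steps.
- In comparison: in the chosen route the positions of all arms are fixed by the connectivity of 6, and the ring-forming step runs under mild, matched-polarity conditions.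

Alternative 3: The arene is disconnected at C4–C5 and C6–C7 with extrusion of CO2. A cyclopentane-fused 2-pyranone supplies C4, C3a, C7a and C7, and an alkyne tethered through the C4 carboxyl as an ester supplies C5 and C6. Heating A6 at high dilution would give a bridged adduct that loses CO2 and delivers the benzene ring and the δ-lactone of A5 together.
- For: the tether makes the regiochemistry absolute and no amine has to be eliminated. The lactone of A5 already separates the C4 carbonyl from the C5 arm oxygen. On regiocontrol this is stronger than the chosen route.
- Against: an ester-substituted pyranone and an electronically neutral internal alkyne are poorly matched, and the ester tether prefers the extended conformation, so forcing temperatures are expected. The pyranone half of A6 has to be built from 7 with the same question of which α-carbon reacts, and then joined to an alkyne half that needs its own synthesis. Opening the lactone to the chloroethyl arm needs chlorinating conditions that the silyl ether would not survive.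
- In comparison: the chosen route offers an electronically matched intermolecular union of two short fragments and an ether, rather than a lactone, as the latent C4/C5 pair.

Key step: step 4

Step 1
Reactants: 1 tetrahydropyran-3-one; 2 dimethyl oxalate
Product: 3 methyl 2-oxo-2-(3-oxooxan-4-yl)acetate
Conditions: LiN(SiMe3)2, THF, −78 °C; then 2, −78 °C → rt; 1 M HCl
Reagents that add atoms: none
Why: Kinetic deprotonation of 1 by the hindered lithium amide should occur at C4, away from the ring oxygen whose lone pairs disfavour enolisation towards C2; crossed Claisen condensation of the lithium enolate with the non-enolisable diester 2 gives 3, held as its lithium chelate so that the acylation is not reversed.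

Step 2
Reactants: 3 methyl 2-oxo-2-(3-oxooxan-4-yl)acetate; 4 methyl (triphenylphosphoranylidene)acetate
Product: 6 methyl 2-oxo-5,6-dihydro-2H,8H-pyrano[3,4-b]pyran-4-carboxylate, via keto diester 5 (not isolated)
Conditions: 4, PhMe, 110 °C; then TsOH·H2O (cat.), 110 °C (−MeOH)
Reagents that add atoms: none
Why: Wittig olefination at the ketone carbonyl next to the ester, the most electrophilic carbonyl of 3, should give 5 as a mixture of alkene isomers; under acid the ring ketone enolises into conjugation, the alkene geometry equilibrates through the dienol, and the enol oxygen acylates the distal ester (6-exo-trig enol lactonisation with loss of methanol) to give the 2-pyranone.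

Step 3
Reactants: 7 3,3-dimethylcyclopentanone; 8 pyrrolidine
Product: 9 1-(4,4-dimethylcyclopent-1-en-1-yl)pyrrolidine
Conditions: TsOH·H2O (cat.), PhMe, reflux, Dean–Stark (−H2O); evaporate, use crude under Ar
Reagents that add atoms: none
Why: Stork enamine formation by acid-catalysed condensation with azeotropic removal of water; the double bond should settle mainly on the side remote from the quaternary carbon for steric reasons, and the two possible enamines interconvert through the iminium ion.

Step 4
Reactants: 6 methyl 2-oxo-5,6-dihydro-2H,8H-pyrano[3,4-b]pyran-4-carboxylate; 9 1-(4,4-dimethylcyclopent-1-en-1-yl)pyrrolidine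
Product: 12 methyl 2,2-dimethyl-4,5-(2-oxabutane-1,4-diyl)indane-6-carboxylate, via bridged lactone 10 (not isolated), via aminocyclohexadiene 11 (not isolated)
Conditions: 9 (1.5 equiv), PhMe, rt → 100 °C (−CO2); then AcOH, 60 °C
Reagents that add atoms: none
Why: Inverse-electron-demand Diels–Alder reaction: the HOMO of enamine 9 and the LUMO of pyranone 6 (lowered by the lactone carbonyl and the C4 ester) are matched, and bonding should be asynchronous, the enamine CH carbon bonding first to one diene terminus and the iminium carbon then closing onto the other to give 10. Retro-(4+2) loss of CO2 from the 2-oxabicyclo[2.2.2]octenone 10 gives 11, and acid-assisted loss of pyrrolidine through a cyclohexadienyl cation aromatises it to 12; the closest known reaction type is the enamine annulation of ester-substituted 2-pyranones to benzoates. The benzene ring is closed intermolecularly as a (4+2) annulation that forms C7–C7a and C3a–C4; no ring is closed by cyclisation of a chain. The stereocentres of 10 and 11 are transient and none remains in 12, so facial and endo/exo selectivity do not matter. Orientation of the partners does not matter either, because exchanging the two enamine carbons only exchanges C1 and C3 of a symmetric 2,2-dimethylcyclopentane. The one selectivity needed is the position of the enamine double bond: the isomer towards the carbon next to C(Me)2 would lead to a 1,1-dimethylindane, but it is the minor isomer, its nucleophilic carbon is neopentyl-like and slow to bond, and the isomers equilibrate through the iminium ion, so the reaction should drain through 9. Acetic acid is added only after 6 is consumed, so that pyrrolidine is released as its salt and cannot open unreacted pyranone.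

Step 5
Reactants: 12 methyl 2,2-dimethyl-4,5-(2-oxabutane-1,4-diyl)indane-6-carboxylate
Product: 13 [2,2-dimethyl-4,5-(2-oxabutane-1,4-diyl)indan-6-yl]methanol
Conditions: LiAlH4, THF, 0 °C
Reagents that add atoms: none
Why: Hydride reduction of the aryl ester to the benzylic alcohol; the cyclic benzylic ether is inert to LiAlH4.

Step 6
Reactants: 13 [2,2-dimethyl-4,5-(2-oxabutane-1,4-diyl)indan-6-yl]methanol
Product: 14 [2,2-dimethyl-4,5-(2-oxabutane-1,4-diyl)indan-6-yl]methyl butanoate
Conditions: PrCOCl, pyridine, DMAP (cat.), CH2Cl2, 0 °C → rt
Reagents that add atoms: butanoyl chloride, CCCC(=O)Cl
Why: Acylation of the primary benzylic alcohol under nucleophilic catalysis; the aryl ester, which would capture the hydroxyethyl arm as a δ-lactone after ether cleavage, is thereby replaced by the final butanoate before the ether is opened.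

Step 7
Reactants: 14 [2,2-dimethyl-4,5-(2-oxabutane-1,4-diyl)indan-6-yl]methyl butanoate
Product: 15 [4-(chloromethyl)-5-(2-hydroxyethyl)-2,2-dimethylindan-6-yl]methyl butanoate
Conditions: BCl3 (1.05 equiv), CH2Cl2, −78 °C; cold H2O; crude used at once
Reagents that add atoms: boron trichloride, ClB(Cl)Cl
Why: Lewis-acid ether cleavage as in the BCl3 cleavage of benzyl ethers: BCl3 binds the more basic ether oxygen and chloride is delivered to the benzylic carbon, whose ionisation is assisted by two ortho alkyl groups; at −78 °C with one equivalent the less basic ester carbonyl of the butanoate should not be engaged, and the alkoxyborane is hydrolysed on cold quench.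

Step 8
Reactants: 15 [4-(chloromethyl)-5-(2-hydroxyethyl)-2,2-dimethylindan-6-yl]methyl butanoate
Product: 16 [4-(chloromethyl)-5-(2-chloroethyl)-2,2-dimethylindan-6-yl]methyl butanoate
Conditions: SOCl2, DMF (cat.), CH2Cl2, 0 °C → rt
Reagents that add atoms: thionyl chloride, O=S(Cl)Cl
Why: Deoxychlorination of the primary alcohol through its chlorosulfite with chloroiminium (Vilsmeier-type) catalysis and SN2 attack by chloride; no base is present, so no alkoxide forms that would re-close the ether onto the benzylic chloride.

Step 9
Reactants: 16 [4-(chloromethyl)-5-(2-chloroethyl)-2,2-dimethylindan-6-yl]methyl butanoate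
Product: 17 [4-(acetoxymethyl)-5-(2-chloroethyl)-2,2-dimethylindan-6-yl]methyl butanoate
Conditions: CsOAc, DMF, rt
Reagents that add atoms: caesium acetate, CC(=O)[O-].[Cs+]
Why: SN2 displacement by the poorly solvated caesium carboxylate in a dipolar aprotic solvent; the benzylic chloride should react far faster than the primary 2-arylethyl chloride, and acetate is too weak a base to eliminate HCl or to cleave the butanoate.

Compound list

1 | tetrahydropyran-3-one (oxan-3-one) | O=C1CCCOC1 | starting material
2 | dimethyl oxalate | COC(=O)C(=O)OC | starting material
3 | methyl 2-oxo-2-(3-oxooxan-4-yl)acetate (largely enolised) | COC(=O)C(=O)C1CCOCC1=O | intermediate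
4 | methyl (triphenylphosphoranylidene)acetate | COC(=O)C=P(c1ccccc1)(c1ccccc1)c1ccccc1 | starting material
5 | dimethyl 2-(3-oxooxan-4-yl)but-2-enedioate (mixture of alkene isomers, not isolated) | COC(=O)C=C(C(=O)OC)C1CCOCC1=O | intermediate
6 | methyl 2-oxo-5,6-dihydro-2H,8H-pyrano[3,4-b]pyran-4-carboxylate | O=C1C=C(C(=O)OC)C2=C(O1)COCC2 | intermediate
7 | 3,3-dimethylcyclopentanone | CC1(C)CCC(=O)C1 | starting material
8 | pyrrolidine | C1CCNC1 | starting material
9 | 1-(4,4-dimethylcyclopent-1-en-1-yl)pyrrolidine | CC1(C)CC=C(C1)N1CCCC1 | intermediate
10 | bridged lactone from (4+2) addition of 9 across C3 and C8a of 6 (2-oxabicyclo[2.2.2]oct-5-en-3-one core, pyrrolidine on the carbon bonded to the former pyranone C3; racemic diastereomer mixture, not isolated) | O=C1OC23COCCC3=C(C(=O)OC)C1C1(N4CCCC4)CC(C)(C)CC12 | intermediate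
11 | 3a,7a-dihydro derivative of 12 with pyrrolidin-1-yl on C7a and hydrogen on C3a (racemic diastereomer mixture, not isolated) | COC(=O)C1=CC2(N3CCCC3)CC(C)(C)CC2C2=C1CCOC2 | intermediate
12 | methyl 2,2-dimethyl-4,5-(2-oxabutane-1,4-diyl)indane-6-carboxylate (C4–CH2–O–CH2–CH2–C5 ring) | COC(=O)c1cc2c(c3c1CCOC3)CC(C)(C)C2 | intermediate
13 | [2,2-dimethyl-4,5-(2-oxabutane-1,4-diyl)indan-6-yl]methanol | OCc1cc2c(c3c1CCOC3)CC(C)(C)C2 | intermediate
14 | [2,2-dimethyl-4,5-(2-oxabutane-1,4-diyl)indan-6-yl]methyl butanoate | CCCC(=O)OCc1cc2c(c3c1CCOC3)CC(C)(C)C2 | intermediate
15 | [4-(chloromethyl)-5-(2-hydroxyethyl)-2,2-dimethylindan-6-yl]methyl butanoate | CCCC(=O)OCc1cc2c(c(CCl)c1CCO)CC(C)(C)C2 | intermediate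
16 | [4-(chloromethyl)-5-(2-chloroethyl)-2,2-dimethylindan-6-yl]methyl butanoate | CCCC(=O)OCc1cc2c(c(CCl)c1CCCl)CC(C)(C)C2 | intermediate
17 | [4-(acetoxymethyl)-5-(2-chloroethyl)-2,2-dimethylindan-6-yl]methyl butanoate | CCCC(=O)OCc1cc2c(c(COC(C)=O)c1CCCl)CC(C)(C)C2 | target

Total step count: 9. Longest linear sequence: 8 steps (steps 1, 2, 4, 5, 6, 7, 8, 9 from tetrahydropyran-3-one); step 3 is a one-step branch that joins at step 4.

Steps least certain to work

Step 4 (key step).
- Risk: enamine formation towards the carbon next to the quaternary centre may be carried into the cycloaddition and give the 1,1-dimethyl regioisomer of the indane. The cycloaddition may also be slow, because a single ester activates a 5,6-dialkylated pyranone, and amine set free too early may open the lactone.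
- Fallback, from 7 (with 6) back to 12: deprotonation of 7 with LiN(i-Pr)2 in THF at −78 °C and silylation with Me3SiCl should give the kinetic enol ether [(4,4-dimethylcyclopent-1-en-1-yl)oxy]trimethylsilane F3, whose double-bond position cannot drift. Heating F3 with 6 in xylene in a sealed tube should give the silyloxy bridged lactone F4 and, after loss of CO2, the silyloxycyclohexadiene F5. Treatment with TsOH should eliminate trimethylsilanol and return the route to 12.

Step 2.
- Risk: 3 is largely enolised, so olefination of the carbonyl next to the ester may be slow, and proton transfer to the ylide may stall the reaction before lactonisation.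
- Fallback, from 1 back to 6 through 5: condensation of 1 with morpholine (TsOH cat., PhMe, Dean–Stark) should give 4-(5,6-dihydro-2H-pyran-3-yl)morpholine F1. Addition of dimethyl acetylenedicarboxylate in MeOH at 0 °C should give the dienamine dimethyl 2-[5-(morpholin-4-yl)-3,6-dihydro-2H-pyran-4-yl]but-2-enedioate F2; the protic solvent protonates the zwitterion before it can close to a cyclobutene, and the six-membered amine avoids the hydrogen shift open to five-membered amine adducts. Aqueous HCl hydrolysis leads to 5, and TsOH in hot PhMe to 6.

Step 7 (and the handling of 15 before step 8).
- Risk: the Lewis acid may ionise the benzylic butanoate as well as the ether. Benzylic cations may alkylate the electron-rich arene of a second molecule at C7. The hydroxy chloride 15 may re-close to 14 on work-up or standing.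
- Fallback, from 14 directly to 16: Ph3PCl2 in hot chlorobenzene phosphonylates the ether oxygen, chloride opens the benzylic C–O bond, and the resulting alkoxyphosphonium chloride collapses to the primary chloride and triphenylphosphine oxide. No free alcohol appears and no boron Lewis acid meets the ester.

Step 9.
- Risk: substitution at the benzylic carbon, which is flanked by two ortho substituents, may be slow enough for attack at the primary chloride or elimination to compete.
- Fallback, from 16 back to 17: silver-assisted hydrolysis (Ag2CO3, aqueous acetone), which only the ionisable benzylic chloride can undergo, should give [5-(2-chloroethyl)-4-(hydroxymethyl)-2,2-dimethylindan-6-yl]methyl butanoate F6. Acetylation with acetic anhydride, pyridine and catalytic DMAP, with no strong base so that the alcohol does not close onto the chloroethyl arm, then gives 17.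

## Further compounds

F1 | step 2 | 4-(5,6-dihydro-2H-pyran-3-yl)morpholine | C1(=CCCOC1)N1CCOCC1
F2 | step 2 | dimethyl 2-[5-(morpholin-4-yl)-3,6-dihydro-2H-pyran-4-yl]but-2-enedioate | COC(=O)C=C(C(=O)OC)C1=C(N2CCOCC2)COCC1
F3 | step 4 | [(4,4-dimethylcyclopent-1-en-1-yl)oxy]trimethylsilane | CC1(C)CC=C(C1)O[Si](C)(C)C
F4 | step 4 | silyloxy bridged lactone (trimethylsilyloxy analogue of 10) | O=C1OC23COCCC3=C(C(=O)OC)C1C1(O[Si](C)(C)C)CC(C)(C)CC12
F5 | step 4 | silyloxycyclohexadiene (trimethylsilyloxy analogue of 11) | COC(=O)C1=CC2(O[Si](C)(C)C)CC(C)(C)CC2C2=C1CCOC2
F0 | step 7 | none | none
F6 | step 9 | [5-(2-chloroethyl)-4-(hydroxymethyl)-2,2-dimethylindan-6-yl]methyl butanoate | CCCC(=O)OCc1cc2c(c(CO)c1CCCl)CC(C)(C)C2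
A1 | alternative 1 | 4,6-bis{[(tert-butyldimethylsilyl)oxy]methyl}-2,2-dimethyl-5-vinylindane | C=Cc1c(CO[Si](C)(C)C(C)(C)C)cc2c(c1CO[Si](C)(C)C(C)(C)C)CC(C)(C)C2
A2 | alternative 1 | 6,8-bis{[(tert-butyldimethylsilyl)oxy]methyl}-2,2-dimethyl-7-vinylspiro[3.5]nona-5,8-dien-7-ol | C=CC1(O)C(CO[Si](C)(C)C(C)(C)C)=CC2(CC(C)(C)C2)C=C1CO[Si](C)(C)C(C)(C)C
A3 | alternative 2 | methyl 6-{[(tert-butyldimethylsilyl)oxy]methyl}-5-(2-methoxy-2-oxoethyl)-2,2-dimethylindane-4-carboxylate | COC(=O)Cc1c(CO[Si](C)(C)C(C)(C)C)cc2c(c1C(=O)OC)CC(C)(C)C2
A4 | alternative 2 | tert-butyl[(7,7-dimethyldeca-2,4,9-triyn-1-yl)oxy]dimethylsilane | C#CCC(C)(C)CC#CC#CCO[Si](C)(C)C(C)(C)C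
A5 | alternative 3 | 2,2-dimethylindane with a δ-lactone from the C4 carboxyl to the C5 ethyl arm (C4–C(=O)–O–CH2–CH2–C5) and a (tert-butyldimethylsilyl)oxymethyl group on C6 | O=C1OCCc2c(CO[Si](C)(C)C(C)(C)C)cc3c(c21)CC(C)(C)C3
A6 | alternative 3 | 5-[(tert-butyldimethylsilyl)oxy]pent-3-yn-1-yl 6,6-dimethyl-3-oxo-3,5,6,7-tetrahydrocyclopenta[c]pyran-4-carboxylate | O=C(OCCC#CCO[Si](C)(C)C(C)(C)C)C1=C2CC(C)(C)CC2=COC1=O
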